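**Remark on the chemistry (assumption):** the target has no stereocentre. Ring A is the benzoyl ring (C1 carries the ester carbon, C2 the hydroxyl, C4 the methoxy, C6 the 2-oxoheptyl chain). Ring B is the benzoic acid ring (C1' carboxyl, C2' hydroxyl, C4' ester oxygen, C6' pentyl).

## Analysis of the target

The target is a depside. Ring A, a 2-hydroxy-4-methoxy-6-(2-oxoheptyl)benzoyl unit, is bound through an aryl ester to the C4' oxygen of ring B, which is olivetolic acid acylated on the oxygen para to its carboxyl group. There is no stereocentre and no fused ring, so the difficulties are regiochemical and chemoselective. The ester carbonyl on C1 of ring A is flanked by the C2 oxygen and the C6 chain, so it is shielded on both sides. The C6 chain places a ketone oxygen six atoms away from that carbonyl. Base or strong acid can therefore turn the depside into a 3-pentylisocoumarin with loss of the ring B phenol, and any activated form of the ring A acid closes to the same isocoumarin before a phenol can be acylated. Ring B ends as a free salicylic acid that decarboxylates on heating, and of the three phenolic oxygens one must stay methylated while two are set free. The ester bond therefore has to be made without activating the ring A carboxyl, and the closing steps have to be neutral. The strategy rests on the contiguous triad C6 (carbon chain), C1 (carboxyl carbon) and C2 (oxygen) of ring A: this is what results when the two carbons of a 3-alkoxyaryne take up a carbon nucleophile and CO2, and the isocoumarin that results is the enol lactone of the keto acid that the depside needs.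

## Retrosynthetic reasoning

**Protecting-group endgame (24 ← 23 ← 22).** The last bonds cut are O–benzyl and O–methyl bonds. The ring B acid is released last, from benzyl ester 23 by hydrogenolysis, because that is the only deprotection that needs neither base nor acid. One step earlier, the two ether oxygens that sit ortho to a carbonyl group (C2 of ring A as methyl ether, C2' of ring B as benzyl ether in 22) are unmasked together by chelation-controlled cleavage with a boron trihalide. The unchelated C4 methoxy group stays. This choice lets ring A travel as a symmetrical dimethyl ether through the aryne chemistry and lets ring B carry only benzyl groups.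

**Ester bond (22 ← 13 + 21).** The cut is made between the ester oxygen and C4' of ring B, not at the acyl C–O bond. An acyl donor made from keto acid 13 would be captured by its own ketone enol and return isocoumarin 12, and the C1 carbonyl is hindered in any case. With the oxygen–aryl bond as the one to be formed, 13 acts as a carboxylate nucleophile and ring B becomes arylboronic acid 21. The forward reaction is a copper-mediated oxidative O-arylation that has to tolerate the ketone and the benzyl groups.

**Keto acid from its enol lactone (13 ← 12).** The carboxyl group and the ketone of 13 are the two halves of an enol lactone. Closing the O–C bond in the retrosynthetic sense gives isocoumarin 12, a neutral and stable storage form. Forward, hydroxide has to open the lactone, and the acid has to be set free without heat.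

**Key disconnection (12 ← 7 + 8 + 9).** Three bonds of 12 are cut: the aryl–C4 bond, the aryl–C1(carbonyl) bond and the O2–C3 bond. What remains is 3,5-dimethoxybenzyne 10 (from silyl triflate 7), hept-1-yne 8 and carbon dioxide 9. The cut is placed here because the two carbon substituents stand on neighbouring ring carbons next to an oxygen, which is the polarity pattern of a 3-alkoxyaryne. The alkyne supplies the benzylic carbon and the ketone carbon at the right oxidation level, and CO2 supplies the carboxyl carbon. Forward, one flask has to deliver the alkynyl group to the aryne carbon remote from oxygen, CO2 to the other, and a 6-endo lactonization.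

**Aryne precursor (7 ← 5 ← 2 ← 1).** The C–Si and O–S bonds of 7 are cut back to the symmetrical phenol 1. A carbamate on the phenol oxygen (2) directs lithiation to the carbon between it and a methoxy group; the two such carbons are equivalent. Silylation gives 5, and exchange of carbamate for triflate gives 7. The symmetry of 1 is the reason for keeping both ring A oxygens as methyl ethers at this stage.

**Ring B partner (21 ← 20 ← 19 ← 18 ← 17 ← 16 ← 14).** The C–B bond of 21 comes from pinacol boronate 20 and this from aryl triflate 19, so the position of boron is fixed by one of the two oxygens of olivetol 14. The benzyl groups of 19 are cut back to hydroxy acid 18, its carboxyl to the aldehyde of 17, the triflate to the free para hydroxyl of 16, and the formyl carbon to an electrophilic formylation of 14. The other resorcinol oxygen survives as the C2' oxygen.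

## Alternatives that were turned down

**Alternative 1:** Ring B is taken apart into acyclic pieces, dibenzyl malonate A2 and (E)-non-3-en-2-one A3.
- Forward key step: conjugate addition of A2 to A3 (bond C1'–C6'), then closure of the methyl ketone enolate onto one ester (bond C2'–C3'). This gives benzyl 2,4-dioxo-6-pentylcyclohexane-1-carboxylate A1. The ring A acid would then be attached to an enol oxygen of A1, and the carbocycle dehydrogenated late.
- For it: the whole ring B skeleton, with carboxyl and pentyl in place, arises in one operation from cheap materials. On this point it is clearly stronger than the present route, which spends six steps on 21.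
- Against it: it leaves the hard part untouched. Ring A still has to be made, and the O-acylation needs an activated ring A acid, which closes to the isocoumarin. A1 has two enolizable oxygens (C2' and C4'), so the site of acylation is not secured. Enol esters of cyclohexane-1,3-diones shift their acyl group to carbon. The late aromatization (halogenation and elimination, or dehydrogenation) would have to spare an electron-rich ring A and a labile ester.
- Comparison: the chosen strategy is longer on ring B, but it forms the ester by carboxylate arylation and needs no oxidation after the two rings are joined.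

**Alternative 2:** Ring A is cut at C1–C6 and traced to an open-chain aryl ester, 4-(benzyloxycarbonyl)-3-hydroxy-5-pentylphenyl 3,5,7-trioxo-8-(2-pentyl-1,3-dioxolan-2-yl)octanoate A5.
- Forward key step: aldol addition of C2 of the chain onto the C7 ketone, dehydration and enolization, giving the ring A resorcylate A4.
- For it: it follows the biosynthetic logic, builds ring A on an ester that already exists (so no hindered esterification), uses no transition metal, and keeps the side-chain ketone masked.
- Against it: A5 is an aryl ester of a β-keto acid, which is a strong acyl donor with a good leaving group. The C5 enol oxygen can close a pyranone with loss of the ring B phenol, and a Claisen closure from C6 to C1 would give an acylphloroglucinol. The base needed for the aldol is the reagent that triggers both. Assembling A5 by polyketone chain extension on an aryl ester is hard to defend. A4 has the C4 hydroxyl free, so one of three phenols must be methylated late, and the ketal still has to come off with acid.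
- Comparison: once A5 exists, this route is the most convergent on paper. The chosen strategy gives that up for preformed aromatic rings, a methyl ether that is present from the first step, and a ring A substitution pattern fixed by aryne polarity.

**Alternative 3:** Ring A is cut at C1–C2 and C5–C6 into 1,3-dimethoxy-1-(trimethylsilyloxy)buta-1,3-diene A7 and the ring B ynoate A8.
- Forward key step: [4+2] cycloaddition of A7 to A8, then loss of methanol, giving the salicylate A6.
- For it: the regiochemistry follows from the polarization of both partners. The C2 hydroxyl comes out free and the C4 oxygen methylated, so no selective ether cleavage is needed. The ester is made beforehand from an unhindered alkynoic acid, and the ketone stays masked. On these three points it is stronger than the chosen route.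
- Against it: ynoates with an alkyl group on the β-carbon are slow dienophiles for this diene class, and the heat they need shortens the life of the diene. The propargylic CH2 of A8 can isomerize to an allenoate. The silyl ketene acetal can attack the aryl ester, and it is quenched by the free C2' hydroxyl. A8 needs its own multi-step synthesis. The dioxolane must finally be removed with acid next to an ester that acid can convert to an isocoumarin.
- Comparison: the chosen strategy has to differentiate the ring A oxygens with a boron trihalide and needs a boronic acid. In return, its key step uses a simple alkyne and CO2, its regiocontrol is of a well-understood kind, and the keto acid is stored as a stable lactone until it is needed.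

Key step: step 4

## Route

Step 1
Reactants: 1 3,5-dimethoxyphenol
Product: 2 3,5-dimethoxyphenyl propan-2-ylcarbamate
Conditions: i-PrNCO, Et3N (cat.), CH2Cl2, rt
Reagents that add atoms: isopropyl isocyanate CC(C)N=C=O
Why: Base-catalysed addition of the phenol O–H across the isocyanate gives the N-monosubstituted aryl carbamate, which directs ortho-metalation and can later be removed by elimination.

Step 2
Reactants: 2 3,5-dimethoxyphenyl propan-2-ylcarbamate
Product: 5 3,5-dimethoxy-2-(trimethylsilyl)phenyl propan-2-ylcarbamate, via N-silyl carbamate 3 (not isolated), via doubly silylated carbamate 4 (not isolated)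
Conditions: TBSOTf, TMEDA, Et2O, 0 °C → rt; n-BuLi, TMEDA, −78 °C; Me3SiCl, −78 °C → rt; aq NaHSO4
Reagents that add atoms: chlorotrimethylsilane C[Si](C)(C)Cl; tert-butyldimethylsilyl trifluoromethanesulfonate CC(C)(C)[Si](C)(C)OS(=O)(=O)C(F)(F)F (its silyl group is carried only by 3 and 4)
Why: Directed ortho-metalation: silylation on nitrogen masks the N–H, and the O-aryl carbamate of 3 steers lithiation to the carbon between carbamate and methoxy (two equivalent sites), which is better activated than C4 between the two methoxy groups. Me3SiCl traps the aryllithium at −78 °C before an anionic ortho-Fries shift can start, and aqueous NaHSO4 takes the silyl group off nitrogen in 4.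

Step 3
Reactants: 5 3,5-dimethoxy-2-(trimethylsilyl)phenyl propan-2-ylcarbamate
Product: 7 3,5-dimethoxy-2-(trimethylsilyl)phenyl trifluoromethanesulfonate, via silyl phenol 6 (not isolated)
Conditions: DBU, Et2NH, MeCN, 40 °C; then PhNTf2, rt
Reagents that add atoms: N-phenylbis(trifluoromethanesulfonimide) O=S(=O)(N(c1ccccc1)S(=O)(=O)C(F)(F)F)C(F)(F)F
Why: DBU removes the carbamate N–H and the phenoxide of 6 is expelled (E1cB), while Et2NH takes up the isocyanate as a urea. The phenoxide is triflated in the same flask by a mild triflyl donor, so the acid-labile aryl–silicon bond never meets acid.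

Step 4
Reactants: 7 3,5-dimethoxy-2-(trimethylsilyl)phenyl trifluoromethanesulfonate; 8 hept-1-yne; 9 carbon dioxide
Product: 12 6,8-dimethoxy-3-pentyl-1H-isochromen-1-one, via 3,5-dimethoxybenzyne 10 (not isolated), via alkynylbenzoate salt 11 (not isolated)
Conditions: CuCl(IPr) (10 mol %; IPr = 1,3-bis(2,6-diisopropylphenyl)imidazol-2-ylidene), CsF, Cs2CO3, CO2 (1 atm), MeCN, 100 °C, sealed vessel
Reagents that add atoms: none
Why: Fluoride attacks silicon in 7 and triflate leaves, giving aryne 10, while Cs2CO3 and CuCl(IPr) turn 8 into the carbene-ligated acetylide of monovalent copper. The acetylide adds across the strained triple bond (carbocupration): the methoxy group next to the aryne withdraws inductively and distorts it, so the alkynyl group bonds to the remote aryne carbon (future C6 of ring A) and copper to the carbon beside oxygen (future C1). The aryl–copper bond inserts CO2 to give carboxylate 11, whose oxygen adds to the copper-activated alkyne at the pentyl-bearing carbon, and protonation of the vinyl copper by a further molecule of 8 or by hydrogen carbonate releases 12 and returns the acetylide. The closest known reaction type is the carbene–copper-catalysed three-component coupling of arynes, terminal alkynes and CO2 to 3-substituted isocoumarins, applied here to a dimethoxy aryne. One ring is closed, the pyranone, by 6-endo-dig attack of oxygen; the 5-exo-dig mode would give an alkylidenephthalide and is disfavoured by the bulky carbene on copper and by the alkyl group, which stabilizes positive character at the distal alkyne carbon. No stereocentre is formed. Three selectivities are needed: aryne regiochemistry (secured by the adjacent methoxy group), three-component over two-component coupling (secured by the CO2 atmosphere and the aprotic medium, so that the aryl copper is carboxylated before it is protonated), and endo over exo lactonization (secured by the catalyst).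

Step 5
Reactants: 12 6,8-dimethoxy-3-pentyl-1H-isochromen-1-one
Product: 13 2,4-dimethoxy-6-(2-oxoheptyl)benzoic acid
Conditions: KOH, EtOH/H2O, reflux; then 1 M HCl, 0 °C
Reagents that add atoms: potassium hydroxide [K+].[OH-] (its oxygen becomes a carboxyl oxygen)
Why: Saponification of the enol lactone: hydroxide adds to C1, the enolate that leaves becomes the ketone, and the carboxylate cannot re-close in base. Cold acidification gives the keto acid, which is used at once because acid and heat return it to 12.

Step 6
Reactants: 14 olivetol (5-pentylbenzene-1,3-diol)
Product: 16 2,4-dihydroxy-6-pentylbenzaldehyde, via aryl iminium chloride 15 (not isolated)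
Conditions: POCl3, DMF, 0 °C → rt; then ice-water, aq NaOH to pH 6
Reagents that add atoms: N,N-dimethylformamide CN(C)C=O (formyl carbon); water O (formyl oxygen)
Why: Vilsmeier–Haack formylation: the chloroiminium electrophile attacks the carbon para to one hydroxyl and ortho to the other, as with orcinol, rather than the more crowded carbon between the two hydroxyls. Hydrolysis of iminium salt 15 gives the aldehyde.

Step 7
Reactants: 16 2,4-dihydroxy-6-pentylbenzaldehyde
Product: 17 4-formyl-3-hydroxy-5-pentylphenyl trifluoromethanesulfonate
Conditions: PhNTf2 (1.0 equiv), Et3N, CH2Cl2, 0 °C → rt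
Reagents that add atoms: N-phenylbis(trifluoromethanesulfonimide) O=S(=O)(N(c1ccccc1)S(=O)(=O)C(F)(F)F)C(F)(F)F
Why: Selective O-sulfonylation: the hydroxyl para to the formyl group is free and the more acidic, whereas the ortho hydroxyl is held in a hydrogen bond to the formyl oxygen, so one equivalent of a mild triflyl donor should react at the para oxygen only.

Step 8
Reactants: 17 4-formyl-3-hydroxy-5-pentylphenyl trifluoromethanesulfonate
Product: 18 2-hydroxy-6-pentyl-4-{[(trifluoromethyl)sulfonyl]oxy}benzoic acid
Conditions: NaClO2, NaH2PO4, 2-methylbut-2-ene, t-BuOH/H2O, rt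
Reagents that add atoms: sodium chlorite [Na+].[O-]Cl=O
Why: Pinnick oxidation converts the aldehyde to the acid in a buffered medium that leaves the aryl triflate alone. 2-Methylbut-2-ene removes HOCl, so the phenol ring, already deactivated by the triflate, is not chlorinated.

Step 9
Reactants: 18 2-hydroxy-6-pentyl-4-{[(trifluoromethyl)sulfonyl]oxy}benzoic acid
Product: 19 benzyl 2-(benzyloxy)-6-pentyl-4-{[(trifluoromethyl)sulfonyl]oxy}benzoate
Conditions: BnBr (excess), K2CO3, DMF, rt → 40 °C
Reagents that add atoms: benzyl bromide BrCc1ccccc1
Why: Carbonate-mediated SN2 alkylation benzylates the carboxylate and then the phenoxide in one operation. Excess benzyl bromide keeps the phenoxide concentration low, so the aryl triflate is not attacked at sulfur.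

Step 10
Reactants: 19 benzyl 2-(benzyloxy)-6-pentyl-4-{[(trifluoromethyl)sulfonyl]oxy}benzoate
Product: 20 benzyl 2-(benzyloxy)-6-pentyl-4-(4,4,5,5-tetramethyl-1,3,2-dioxaborolan-2-yl)benzoate
Conditions: B2pin2, Pd(dppf)Cl2, KOAc, 1,4-dioxane, 90 °C
Reagents that add atoms: bis(pinacolato)diboron CC1(C)OB(OC1(C)C)B1OC(C)(C)C(C)(C)O1
Why: Miyaura borylation: zerovalent palladium inserts into the unhindered aryl triflate, which is activated by the para ester; acetate-assisted transmetalation with the diboron and reductive elimination follow. Benzyl ether and benzyl ester are inert.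

Step 11
Reactants: 20 benzyl 2-(benzyloxy)-6-pentyl-4-(4,4,5,5-tetramethyl-1,3,2-dioxaborolan-2-yl)benzoate
Product: 21 [3-(benzyloxy)-4-(benzyloxycarbonyl)-5-pentylphenyl]boronic acid
Conditions: NaIO4, NH4OAc, acetone/H2O, rt
Reagents that add atoms: water O
Why: Oxidative removal of the diol: periodate cleaves the pinacol released in the hydrolysis equilibrium to acetone, which pulls the boronic ester over to the free boronic acid at room temperature and near-neutral pH.

Step 12
Reactants: 13 2,4-dimethoxy-6-(2-oxoheptyl)benzoic acid; 21 [3-(benzyloxy)-4-(benzyloxycarbonyl)-5-pentylphenyl]boronic acid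
Product: 22 benzyl 2-(benzyloxy)-4-{[2,4-dimethoxy-6-(2-oxoheptyl)benzoyl]oxy}-6-pentylbenzoate
Conditions: Cu(OTf)2 (0.4 equiv), urea, EtOAc, 60 °C, air
Reagents that add atoms: none
Why: Chan–Lam-type oxidative C–O coupling: the carboxylate binds divalent copper, the aryl group moves from boron to copper, and reductive elimination from a trivalent copper aryl carboxylate forms the C4'–O bond, with air reoxidizing the metal. The acid acts as the nucleophile, so its shielded carbonyl is not attacked and no activated acyl species exists that the ketone enol could capture.

Step 13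
Reactants: 22 benzyl 2-(benzyloxy)-4-{[2,4-dimethoxy-6-(2-oxoheptyl)benzoyl]oxy}-6-pentylbenzoate
Product: 23 benzyl 2-hydroxy-4-{[2-hydroxy-4-methoxy-6-(2-oxoheptyl)benzoyl]oxy}-6-pentylbenzoate
Conditions: BCl3, CH2Cl2, −78 → 0 °C; then H2O, 0 °C
Reagents that add atoms: none
Why: Chelation-controlled ether cleavage: BCl3 binds a carbonyl oxygen and the ortho ether oxygen in a six-membered chelate, and chloride removes the methyl group at C2 of ring A and the benzyl group at C2' of ring B. The unchelated C4 methoxy group, the aryl ester, the ketone and, at this temperature, the benzyl ester should stay.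

Step 14
Reactants: 23 benzyl 2-hydroxy-4-{[2-hydroxy-4-methoxy-6-(2-oxoheptyl)benzoyl]oxy}-6-pentylbenzoate
Product: 24 2-hydroxy-4-{[2-hydroxy-4-methoxy-6-(2-oxoheptyl)benzoyl]oxy}-6-pentylbenzoic acid (target)
Conditions: H2 (1 atm), Pd/C, EtOAc, rt
Reagents that add atoms: none
Why: Hydrogenolysis of the benzyl ester over Pd/C in a neutral solvent releases the acid without base, so neither the depside ester nor the salicylic acid is endangered. The non-conjugated ketone is not reduced under these conditions.

## Compound list

1 | 3,5-dimethoxyphenol | COc1cc(O)cc(OC)c1 | starting material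
2 | 3,5-dimethoxyphenyl propan-2-ylcarbamate | COc1cc(OC)cc(OC(=O)NC(C)C)c1 | intermediate
3 | 3,5-dimethoxyphenyl N-(tert-butyldimethylsilyl)-N-(propan-2-yl)carbamate (not isolated) | COc1cc(OC)cc(OC(=O)N(C(C)C)[Si](C)(C)C(C)(C)C)c1 | intermediate
4 | 3,5-dimethoxy-2-(trimethylsilyl)phenyl N-(tert-butyldimethylsilyl)-N-(propan-2-yl)carbamate (not isolated) | COc1cc(OC)c([Si](C)(C)C)c(OC(=O)N(C(C)C)[Si](C)(C)C(C)(C)C)c1 | intermediate
5 | 3,5-dimethoxy-2-(trimethylsilyl)phenyl propan-2-ylcarbamate | COc1cc(OC)c([Si](C)(C)C)c(OC(=O)NC(C)C)c1 | intermediate
6 | 3,5-dimethoxy-2-(trimethylsilyl)phenol (not isolated) | COc1cc(O)c([Si](C)(C)C)c(OC)c1 | intermediate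
7 | 3,5-dimethoxy-2-(trimethylsilyl)phenyl trifluoromethanesulfonate | COc1cc(OC)c([Si](C)(C)C)c(OS(=O)(=O)C(F)(F)F)c1 | intermediate
8 | hept-1-yne | CCCCCC#C | starting material
9 | carbon dioxide | O=C=O | starting material
10 | 3,5-dimethoxybenzyne (not isolated) | COC1=CC(OC)=CC#C1 | intermediate
11 | 2-(hept-1-yn-1-yl)-4,6-dimethoxybenzoate, formed as the carboxylate of monovalent copper and drawn as its caesium salt (not isolated) | CCCCCC#Cc1cc(OC)cc(OC)c1C(=O)[O-].[Cs+] | intermediate
12 | 6,8-dimethoxy-3-pentyl-1H-isochromen-1-one | CCCCCC1=Cc2cc(OC)cc(OC)c2C(=O)O1 | intermediate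
13 | 2,4-dimethoxy-6-(2-oxoheptyl)benzoic acid | CCCCCC(=O)Cc1cc(OC)cc(OC)c1C(=O)O | intermediate
14 | olivetol (5-pentylbenzene-1,3-diol) | CCCCCc1cc(O)cc(O)c1 | starting material
15 | [(2,4-dihydroxy-6-pentylphenyl)methylidene]dimethylammonium chloride (not isolated) | CCCCCc1cc(O)cc(O)c1C=[N+](C)C.[Cl-] | intermediate
16 | 2,4-dihydroxy-6-pentylbenzaldehyde | CCCCCc1cc(O)cc(O)c1C=O | intermediate
17 | 4-formyl-3-hydroxy-5-pentylphenyl trifluoromethanesulfonate | CCCCCc1cc(OS(=O)(=O)C(F)(F)F)cc(O)c1C=O | intermediate
18 | 2-hydroxy-6-pentyl-4-{[(trifluoromethyl)sulfonyl]oxy}benzoic acid | CCCCCc1cc(OS(=O)(=O)C(F)(F)F)cc(O)c1C(=O)O | intermediate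
19 | benzyl 2-(benzyloxy)-6-pentyl-4-{[(trifluoromethyl)sulfonyl]oxy}benzoate | CCCCCc1cc(OS(=O)(=O)C(F)(F)F)cc(OCc2ccccc2)c1C(=O)OCc1ccccc1 | intermediate
20 | benzyl 2-(benzyloxy)-6-pentyl-4-(4,4,5,5-tetramethyl-1,3,2-dioxaborolan-2-yl)benzoate | CCCCCc1cc(B2OC(C)(C)C(C)(C)O2)cc(OCc2ccccc2)c1C(=O)OCc1ccccc1 | intermediate
21 | [3-(benzyloxy)-4-(benzyloxycarbonyl)-5-pentylphenyl]boronic acid | CCCCCc1cc(B(O)O)cc(OCc2ccccc2)c1C(=O)OCc1ccccc1 | intermediate
22 | benzyl 2-(benzyloxy)-4-{[2,4-dimethoxy-6-(2-oxoheptyl)benzoyl]oxy}-6-pentylbenzoate | CCCCCC(=O)Cc1cc(OC)cc(OC)c1C(=O)Oc1cc(OCc2ccccc2)c(C(=O)OCc2ccccc2)c(CCCCC)c1 | intermediate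
23 | benzyl 2-hydroxy-4-{[2-hydroxy-4-methoxy-6-(2-oxoheptyl)benzoyl]oxy}-6-pentylbenzoate | CCCCCC(=O)Cc1cc(OC)cc(O)c1C(=O)Oc1cc(O)c(C(=O)OCc2ccccc2)c(CCCCC)c1 | intermediate
24 | 2-hydroxy-4-{[2-hydroxy-4-methoxy-6-(2-oxoheptyl)benzoyl]oxy}-6-pentylbenzoic acid | CCCCCC(=O)Cc1cc(OC)cc(O)c1C(=O)Oc1cc(O)c(C(=O)O)c(CCCCC)c1 | target

## Step count and least certain steps

Total: 14 steps. Longest linear sequence: 9 steps (steps 6 to 14, from olivetol 14). The ring A branch runs over 8 steps (steps 1 to 5 and 12 to 14).

**Step 4 (key step).** Three things can go wrong. The aryl–copper intermediate may be protonated before it inserts CO2, which would end in a plain hydroalkynylation of the aryne. The copper acetylide may be carboxylated directly, which consumes 8 and CO2. The carboxylate may close in the 5-exo mode. All three become more likely because the copper-bearing carbon is crowded by the neighbouring methoxy group. The fallback sets out from 7 and builds the same ortho pair stepwise. The aryne is generated with KF and 18-crown-6 in THF in the presence of dimethyl malonate and inserts into a carbon–carbon bond of the malonate, with the same regiochemistry, to give methyl 2-(2-methoxy-2-oxoethyl)-4,6-dimethoxybenzoate F1. Saponification with aqueous NaOH in methanol gives 2-(carboxymethyl)-4,6-dimethoxybenzoic acid F2. Heating F2 with hexanoyl chloride at about 200 °C (C-acylation of the homophthalic anhydride formed in the flask, decarboxylation and enol lactonization) returns to the route at 12.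

**Step 12.** Cu(OTf)2 is a Lewis acid and may re-close keto acid 13 to isocoumarin 12 before the coupling takes place. The boronic acid may be lost through oxidative hydroxylation or protodeboronation. The activated CH2 between ring A and the ketone may be oxidized by copper and air. The fallback sets out from 21 and avoids copper. With 2-(diacetoxyiodo)-1,3,5-trimethylbenzene and BF3·OEt2 in CH2Cl2, 21 is converted into [3-(benzyloxy)-4-(benzyloxycarbonyl)-5-pentylphenyl](2,4,6-trimethylphenyl)iodonium tetrafluoroborate F3. The potassium salt of 13 (from t-BuOK) is then arylated by F3 in toluene at 100 °C through ligand coupling on iodine, the electron-poor ring B aryl being transferred in preference to mesityl, and the route is rejoined at 22.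

**Step 13.** The boron Lewis acid activates the chelated ring A ester, and the ketone oxygen may attack it, with loss of the ring B phenol and closure to an isocoumarin. Partial loss of the benzyl ester or of the C4 methyl ether is also possible. The fallback moves the ether cleavage to a stage where no depside exists, and sets out from 12.
- BCl3 in CH2Cl2 cleaves the peri methyl ether of 12 and gives 8-hydroxy-6-methoxy-3-pentyl-1H-isochromen-1-one F4.
- BnBr and K2CO3 give 8-(benzyloxy)-6-methoxy-3-pentyl-1H-isochromen-1-one F5.
- KOH opens the lactone to 2-(benzyloxy)-4-methoxy-6-(2-oxoheptyl)benzoic acid F6.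
- The copper-mediated coupling of step 12 with 21 gives benzyl 2-(benzyloxy)-4-{[2-(benzyloxy)-4-methoxy-6-(2-oxoheptyl)benzoyl]oxy}-6-pentylbenzoate F7.
- A single hydrogenolysis (H2, Pd/C, EtOAc) removes all three benzyl groups and arrives at 24.

**Step 2.** Lithiation may compete at C4 between the two methoxy groups, the lithiated carbamate may undergo an anionic ortho-Fries shift if the temperature rises, and the electron-rich aryl silane may lose silicon during an acidic work-up. The fallback sets out from 1 and uses no directed metalation. Ortho-selective bromination (NBS, catalytic i-Pr2NH, CH2Cl2) gives 2-bromo-3,5-dimethoxyphenol F8, and hexamethyldisilazane converts it into (2-bromo-3,5-dimethoxyphenoxy)trimethylsilane F9. n-BuLi in THF at −78 °C then effects bromine–lithium exchange and a 1,3 shift of silicon from oxygen to carbon (retro-Brook), and the resulting lithium salt of 6 is quenched with Tf2O to rejoin the route at 7.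

## Further compounds

F1 | step 4 | methyl 2-(2-methoxy-2-oxoethyl)-4,6-dimethoxybenzoate | COC(=O)Cc1cc(OC)cc(OC)c1C(=O)OC
F2 | step 4 | 2-(carboxymethyl)-4,6-dimethoxybenzoic acid | OC(=O)Cc1cc(OC)cc(OC)c1C(=O)O
F3 | step 12 | [3-(benzyloxy)-4-(benzyloxycarbonyl)-5-pentylphenyl](2,4,6-trimethylphenyl)iodonium tetrafluoroborate | CCCCCc1cc([I+]c2c(C)cc(C)cc2C)cc(OCc2ccccc2)c1C(=O)OCc1ccccc1.F[B-](F)(F)F
F4 | step 13 | 8-hydroxy-6-methoxy-3-pentyl-1H-isochromen-1-one | CCCCCC1=Cc2cc(OC)cc(O)c2C(=O)O1
F5 | step 13 | 8-(benzyloxy)-6-methoxy-3-pentyl-1H-isochromen-1-one | CCCCCC1=Cc2cc(OC)cc(OCc3ccccc3)c2C(=O)O1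
F6 | step 13 | 2-(benzyloxy)-4-methoxy-6-(2-oxoheptyl)benzoic acid | CCCCCC(=O)Cc1cc(OC)cc(OCc2ccccc2)c1C(=O)O
F7 | step 13 | benzyl 2-(benzyloxy)-4-{[2-(benzyloxy)-4-methoxy-6-(2-oxoheptyl)benzoyl]oxy}-6-pentylbenzoate | CCCCCC(=O)Cc1cc(OC)cc(OCc2ccccc2)c1C(=O)Oc1cc(OCc2ccccc2)c(C(=O)OCc2ccccc2)c(CCCCC)c1
F8 | step 2 | 2-bromo-3,5-dimethoxyphenol | COc1cc(O)c(Br)c(OC)c1
F9 | step 2 | (2-bromo-3,5-dimethoxyphenoxy)trimethylsilane | COc1cc(O[Si](C)(C)C)c(Br)c(OC)c1
A1 | alternative 1 | benzyl 2,4-dioxo-6-pentylcyclohexane-1-carboxylate (racemic, trans) | CCCCC[C@H]1CC(=O)CC(=O)[C@@H]1C(=O)OCc1ccccc1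
A2 | alternative 1 | dibenzyl malonate | O=C(CC(=O)OCc1ccccc1)OCc1ccccc1
A3 | alternative 1 | (E)-non-3-en-2-one | CCCCC/C=C/C(C)=O
A4 | alternative 2 | 4-(benzyloxycarbonyl)-3-hydroxy-5-pentylphenyl 2,4-dihydroxy-6-[(2-pentyl-1,3-dioxolan-2-yl)methyl]benzoate | CCCCCC1(Cc2cc(O)cc(O)c2C(=O)Oc2cc(O)c(C(=O)OCc3ccccc3)c(CCCCC)c2)OCCO1
A5 | alternative 2 | 4-(benzyloxycarbonyl)-3-hydroxy-5-pentylphenyl 3,5,7-trioxo-8-(2-pentyl-1,3-dioxolan-2-yl)octanoate | CCCCCC1(CC(=O)CC(=O)CC(=O)CC(=O)Oc2cc(O)c(C(=O)OCc3ccccc3)c(CCCCC)c2)OCCO1
A6 | alternative 3 | 4-(benzyloxycarbonyl)-3-hydroxy-5-pentylphenyl 2-hydroxy-4-methoxy-6-[(2-pentyl-1,3-dioxolan-2-yl)methyl]benzoate | CCCCCC1(Cc2cc(OC)cc(O)c2C(=O)Oc2cc(O)c(C(=O)OCc3ccccc3)c(CCCCC)c2)OCCO1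
A7 | alternative 3 | 1,3-dimethoxy-1-(trimethylsilyloxy)buta-1,3-diene | C=C(OC)C=C(OC)O[Si](C)(C)C
A8 | alternative 3 | 4-(benzyloxycarbonyl)-3-hydroxy-5-pentylphenyl 4-(2-pentyl-1,3-dioxolan-2-yl)but-2-ynoate | CCCCCC1(CC#CC(=O)Oc2cc(O)c(C(=O)OCc3ccccc3)c(CCCCC)c2)OCCO1
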